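The readings are simulated with constants of no real substance, and the scatter is random.

| flask | substrate | time |
|---|---|---|
| violet | 0.0800 M |  |
| teal | 0.0480 M |  |
| blue | 0.240 M |  |
| red | 0.0800 M | 48 min |

- violet run (time / min: [target] / M): 0.48: 0.0033; 0.76: 0.0037; 1.2: 0.0073; 1.9: 0.0124; 3.0: 0.0197; 4.8: 0.0312; 7.6: 0.0410; 12: 0.0491
- teal run (time / min: [target] / M): 0.48: 0.0017; 0.76: 0.0034; 1.2: 0.0049; 1.9: 0.0084; 3.0: 0.0119; 4.8: 0.0174; 7.6: 0.0218; 12: 0.0295
- blue run (time / min: [target] / M): 0.48: 0.0109; 0.76: 0.0164; 1.2: 0.0270; 1.9: 0.0452; 3.0: 0.0751; 4.8: 0.1209; 7.6: 0.1645; 12: 0.1747

(readings scatter by 8 × 10⁻⁴ M)

* apparent order in [substrate] of the starting rate, round the charge of the violet run (the rate where two percent of its substrate have turned into target) (one fixed amount of target, the same in the runs compared)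
* target in the red run at 48 min, as a share of the substrate charged

- Overall: substrate -> target.
- Constant volume, constant temperature.
- An order is taken over about fifteen percent of the charge, up and down.

**Fill time.** Divide a charge by its starting rate. Near 0.0124 M of target the violet run climbs by 0.00689 M min⁻¹, which gives a fill time of 11.6 min. Near 0.0109 M of target the blue run, with 3.00 times that charge, climbs by 0.0216 M min⁻¹ and gives 11.1 min. The ratio of those two rates puts the order near 1.04, as a reading.

**Loss time.** At 12 min the blue run stands at 0.1747 M, short of its charge by 0.0653 M. Take that gap as target lost in proportion to the target present. The area under the target curve, divided by the gap, then gives a loss time of 22.0 min. Any substrate still unturned in the gap would lengthen it.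

**Both ends joined.** The loss time is longer than the fill time, by a ratio of 1.90, so target is made first and lost afterwards, as in consecutive steps. Target born on average at the fill time and dying over the loss time leaves the red run, with the violet charge, 19.1% at 48 min.

**The forecast.** The forecast differs from this reckoning on the share: it gives order 1 and 71%, “an extrapolation rather than a measured value”.

**The flask.** The simulation gives order 1.0 and 25.8%.

    substrate → target (0.01830 min⁻¹)
    substrate + target → 2 target (1.236 L mol⁻¹ min⁻¹)
    substrate → target (0.06960 min⁻¹)
    target → decomposed product (0.03462 min⁻¹)

That share stands 6.7 percentage points above the reckoned 19.1%. With the step from target to decomposed product taken away, the red run holds >99.9% at 48 min, so that step is the main reason for the 74 points missing. The red run without the step from substrate to target holds 35.9%, and on the loss time as read from the blue run, 22.0 min, the distance between those two shares reckons as target born 7.27 min later on average in that run.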